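## Retrosynthetic overview

1. Last C–C bond: C7'–C1' by Pd-catalysed Negishi sp3–sp2 coupling of the alkylzinc from iodide 12 (east half, C8 and C8' set) with aryl bromide 22 (syringyl ring carrying the complete threo side chain). Two deprotections follow.
2. Iodide 12: C7–C1 bond and the C8 stereocentre from a CuH/Pd dual-catalytic anti-Markovnikov hydroarylation (proposed new step) of alkene 9 with aryl bromide 4. Alkene 9 comes from (R)-Roche ester, which supplies C8'.
3. Bromide 22: C8''–O bond by Mitsunobu inversion of methyl (R)-lactate with 4-bromo-2,6-dimethoxyphenol (16); C7''–aryl bond via Weinreb amide and the Grignard of 4; C7'' by CBS reduction.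
4. Arenes: 4 from anisole (ortho-hydroxylation, bromination, benzylation), used twice; 16 from resorcinol (methylation, ortho-hydroxylation, bromination).
5. No ring is formed in the route; the three benzene rings come from anisole (twice) and resorcinol.

Assumption: (S)-DTBM-SEGPHOS is taken as the ligand enantiomer that delivers hydride to the face of 9 giving C8 = S (by analogy with CuH additions to 1,1-dialkyl alkenes, and matched with the substrate's anti preference). If the first run shows the opposite sense, the (R)-ligand is used with no other change.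

## Route

**Step 1**
Reactants: 1, anisole
Product: 2, 2-methoxyphenol
Conditions: n-BuLi, TMEDA, Et2O, 0 °C to rt; B(OMe)3, −78 °C to rt; H2O2, AcOH, 0 °C
Reagents that add atoms: hydrogen peroxide, OO
Why: Directed ortho-metalation by OMe, borylation and oxidation of the C–B bond give the ortho-phenol (DoM / borate oxidation).

**Step 2**
Reactants: 2, 2-methoxyphenol
Product: 3, 4-bromo-2-methoxyphenol
Conditions: NBS, MeCN, 0 °C to rt
Reagents that add atoms: N-bromosuccinimide, O=C1CCC(=O)N1Br
Why: Electrophilic aromatic bromination goes para to the free OH, the strongest activator.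

**Step 3**
Reactants: 3, 4-bromo-2-methoxyphenol
Product: 4, 1-(benzyloxy)-4-bromo-2-methoxybenzene
Conditions: BnBr, K2CO3, DMF, rt
Reagents that add atoms: benzyl bromide, BrCc1ccccc1
Why: Williamson etherification masks the phenol for the later Grignard, CuH and zinc chemistry.

**Step 4**
Reactants: 5, methyl (R)-3-hydroxy-2-methylpropanoate ((R)-Roche ester)
Product: 6, methyl (R)-3-[(tert-butyldimethylsilyl)oxy]-2-methylpropanoate
Conditions: TBSCl, imidazole, CH2Cl2, rt
Reagents that add atoms: TBSCl, CC(C)(C)[Si](C)(C)Cl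
Why: Standard silylation of the primary alcohol; the stereocentre (future C8') is untouched.

**Step 5**
Reactants: 6, TBS-protected Roche ester
Product: 7, (R)-3-[(tert-butyldimethylsilyl)oxy]-N-methoxy-N,2-dimethylpropanamide
Conditions: MeNH(OMe)·HCl, i-PrMgCl, THF, −20 to 0 °C
Reagents that add atoms: N,O-dimethylhydroxylamine hydrochloride, CNOC.Cl
Why: Weinreb amide formation via the magnesium amide occurs at low temperature without α-epimerisation.

**Step 6**
Reactants: 7, Weinreb amide
Product: 8, (R)-4-[(tert-butyldimethylsilyl)oxy]-3-methylbutan-2-one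
Conditions: MeMgBr, THF, 0 °C; cold aq. NH4Cl
Reagents that add atoms: methylmagnesium bromide, C[Mg]Br
Why: Weinreb ketone synthesis; the chelated tetrahedral intermediate prevents over-addition.

**Step 7**
Reactants: 8, methyl ketone
Product: 9, (S)-tert-butyl[(2,3-dimethylbut-3-en-1-yl)oxy]dimethylsilane
Conditions: Zn, CH2Br2, TiCl4, THF/CH2Cl2, 0 °C to rt
Reagents that add atoms: dibromomethane, BrCBr
Why: Takai–Lombardo methylenation is non-basic, so the α-stereocentre is not epimerised (the descriptor changes to S only through CIP priorities).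

**Step 8**
Reactants: 9, (S)-alkene (1.5 equiv); 4, 1-(benzyloxy)-4-bromo-2-methoxybenzene
Product: 10, tert-butyl{[(2S,3S)-4-(4-benzyloxy-3-methoxyphenyl)-2,3-dimethylbutyl]oxy}dimethylsilane
Conditions: Cu(OAc)2 (5 mol%), (S)-DTBM-SEGPHOS (5.5 mol%), [Pd(cinnamyl)Cl]2 (2 mol%), BrettPhos (4.4 mol%), Me(MeO)2SiH (3 equiv), NaOTMS (2 equiv), THF, 45 °C
Reagents that add atoms: none (the silane supplies only H)
Why: Proposed new method: a catalyst-controlled diastereoselective CuH/Pd anti-Markovnikov hydroarylation of an α-branched 1,1-dialkyl alkene, in which L*CuH adds across the C=C with Cu on the terminal CH2 and H delivered to C3 on the face chosen by the DTBM-SEGPHOS pocket (methyl versus α-branched alkyl discrimination, reinforced by the A1,3-minimised anti preference of the allylic stereocentre) to set C8 = S, after which the primary alkylcopper transmetalates to BrettPhos–Pd(Ar)Br from 4 and C(sp3)–C(sp2) reductive elimination forms the C7–C1 bond while NaOTMS and silane regenerate CuH; the closest known reactions are CuH/Pd anti-Markovnikov hydroarylation of terminal alkenes and enantioselective CuH hydroamination of 1,1-disubstituted alkenes, neither shown for diastereocontrolled construction of a vicinal dimethyl array.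

**Step 9**
Reactants: 10, silyl ether
Product: 11, (2S,3S)-4-(4-benzyloxy-3-methoxyphenyl)-2,3-dimethylbutan-1-ol
Conditions: TBAF, THF, rt
Reagents that add atoms: none
Why: Fluoride cleaves the primary TBS ether; the aryl benzyl ether is inert.

**Step 10**
Reactants: 11, primary alcohol
Product: 12, 1-(benzyloxy)-4-[(2S,3S)-4-iodo-2,3-dimethylbutyl]-2-methoxybenzene
Conditions: I2, PPh3, imidazole, CH2Cl2, 0 °C to rt
Reagents that add atoms: iodine, II
Why: Appel iodination at the primary carbon; neither stereocentre is involved.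

**Step 11**
Reactants: 13, resorcinol
Product: 14, 1,3-dimethoxybenzene
Conditions: MeI (2.5 equiv), K2CO3, acetone, reflux
Reagents that add atoms: iodomethane, CI
Why: Double Williamson O-methylation.

**Step 12**
Reactants: 14, 1,3-dimethoxybenzene
Product: 15, 2,6-dimethoxyphenol
Conditions: n-BuLi, THF, 0 °C to rt; B(OMe)3, −78 °C to rt; H2O2, AcOH, 0 °C
Reagents that add atoms: hydrogen peroxide, OO
Why: Directed ortho-metalation occurs at C2, flanked by both OMe groups, and borate oxidation gives the phenol.

**Step 13**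
Reactants: 15, 2,6-dimethoxyphenol
Product: 16, 4-bromo-2,6-dimethoxyphenol
Conditions: NBS, CHCl3 (1% EtOH), −45 °C to rt
Reagents that add atoms: N-bromosuccinimide, O=C1CCC(=O)N1Br
Why: The free OH directs bromination to its para position, and low temperature suppresses oxidation to the quinone.

**Step 14**
Reactants: 16, 4-bromo-2,6-dimethoxyphenol; 17, methyl (R)-lactate
Product: 18, methyl (S)-2-(4-bromo-2,6-dimethoxyphenoxy)propanoate
Conditions: PPh3, DIAD, THF, 0 °C to rt
Reagents that add atoms: none
Why: Mitsunobu etherification with clean SN2 inversion at the lactate carbon sets C8'' = S.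

**Step 15**
Reactants: 18, aryloxy ester
Product: 19, (S)-2-(4-bromo-2,6-dimethoxyphenoxy)-N-methoxy-N-methylpropanamide
Conditions: MeNH(OMe)·HCl, i-PrMgCl, THF, −20 °C
Reagents that add atoms: N,O-dimethylhydroxylamine hydrochloride, CNOC.Cl
Why: Weinreb amide formation at low temperature; the electron-rich aryl bromide does not exchange with i-PrMgCl and C8'' is retained.

**Step 16**
Reactants: 19, Weinreb amide; 4, 1-(benzyloxy)-4-bromo-2-methoxybenzene
Product: 20, (S)-1-(4-benzyloxy-3-methoxyphenyl)-2-(4-bromo-2,6-dimethoxyphenoxy)propan-1-one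
Conditions: 4, Mg, THF, 40 °C (ArMgBr); then 19, THF, 0 °C; cold aq. NH4Cl
Reagents that add atoms: none
Why: Weinreb ketone synthesis; a Grignard rather than an aryllithium avoids halogen–metal exchange with the aryl bromide of 19.

**Step 17**
Reactants: 20, α-aryloxy ketone
Product: 21, (1S,2S)-1-(4-benzyloxy-3-methoxyphenyl)-2-(4-bromo-2,6-dimethoxyphenoxy)propan-1-ol (threo)
Conditions: (S)-Me-CBS (0.5 equiv), BH3·SMe2, THF, −20 °C
Reagents that add atoms: none
Why: Corey–Bakshi–Shibata reduction with the aryl group as the large substituent delivers hydride to give C7'' = S, matched with the Felkin–Anh (non-chelate) preference for the threo alcohol; the non-basic conditions leave C8'' intact.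

**Step 18**
Reactants: 21, threo alcohol
Product: 22, tert-butyl{[(1S,2S)-1-(4-benzyloxy-3-methoxyphenyl)-2-(4-bromo-2,6-dimethoxyphenoxy)propyl]oxy}dimethylsilane
Conditions: TBSOTf, 2,6-lutidine, CH2Cl2, 0 °C
Reagents that add atoms: TBSOTf, CC(C)(C)[Si](C)(C)OS(=O)(=O)C(F)(F)F
Why: Silyl triflate protects the hindered benzylic alcohol so it cannot quench the alkylzinc.

**Step 19**
Reactants: 12, alkyl iodide; 22, aryl bromide
Product: 23, the 4,4''-di-O-benzyl-7''-O-TBS derivative of the target (7''S,8S,8'R,8''S)
Conditions: 12, Zn dust (TMSCl/BrCH2CH2Br-activated), LiCl, THF, 40 °C; then 22, Pd(OAc)2 (3 mol%), SPhos (6 mol%), THF, 50 °C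
Reagents that add atoms: none
Why: Negishi C(sp3)–C(sp2) coupling of a primary alkylzinc with an unhindered aryl bromide forms C7'–C1'; no stereocentre is at a reacting carbon.

**Step 20**
Reactants: 23, protected sesquineolignan
Product: 24, the 4,4''-di-O-benzyl ether of the target (free 7''-OH)
Conditions: TBAF, AcOH (1 equiv), THF, rt
Reagents that add atoms: none
Why: Buffered fluoride desilylation; no acid is present that could ionise the benzylic C7''–O bond.

**Step 21**
Reactants: 24, bis-benzyl ether
Product: 25, (+)-(7''S,8S,8'R,8''S)-4,4''-dihydroxy-3,3',3'',5'-tetramethoxy-4',8''-oxy-8,8'-sesquineolignan-7''-ol (target)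
Conditions: H2 (1 atm), 10% Pd/C, EtOAc/MeOH, rt
Reagents that add atoms: none
Why: Neutral hydrogenolysis removes both aryl benzyl ethers; the secondary benzylic alcohol and the alkyl aryl ether are stable under these conditions.

## Compound list

1 | anisole | COc1ccccc1 | starting material
2 | 2-methoxyphenol | COc1ccccc1O | intermediate
3 | 4-bromo-2-methoxyphenol | COc1cc(Br)ccc1O | intermediate
4 | 1-(benzyloxy)-4-bromo-2-methoxybenzene | COc1cc(Br)ccc1OCc1ccccc1 | intermediate
5 | methyl (R)-3-hydroxy-2-methylpropanoate | COC(=O)[C@H](C)CO | starting material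
6 | methyl (R)-3-[(tert-butyldimethylsilyl)oxy]-2-methylpropanoate | COC(=O)[C@H](C)CO[Si](C)(C)C(C)(C)C | intermediate
7 | (R)-3-[(tert-butyldimethylsilyl)oxy]-N-methoxy-N,2-dimethylpropanamide | CON(C)C(=O)[C@H](C)CO[Si](C)(C)C(C)(C)C | intermediate
8 | (R)-4-[(tert-butyldimethylsilyl)oxy]-3-methylbutan-2-one | CC(=O)[C@H](C)CO[Si](C)(C)C(C)(C)C | intermediate
9 | (S)-tert-butyl[(2,3-dimethylbut-3-en-1-yl)oxy]dimethylsilane | C=C(C)[C@H](C)CO[Si](C)(C)C(C)(C)C | intermediate
10 | tert-butyl{[(2S,3S)-4-(4-benzyloxy-3-methoxyphenyl)-2,3-dimethylbutyl]oxy}dimethylsilane | COc1cc(C[C@H](C)[C@H](C)CO[Si](C)(C)C(C)(C)C)ccc1OCc1ccccc1 | intermediate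
11 | (2S,3S)-4-(4-benzyloxy-3-methoxyphenyl)-2,3-dimethylbutan-1-ol | COc1cc(C[C@H](C)[C@H](C)CO)ccc1OCc1ccccc1 | intermediate
12 | 1-(benzyloxy)-4-[(2S,3S)-4-iodo-2,3-dimethylbutyl]-2-methoxybenzene | COc1cc(C[C@H](C)[C@H](C)CI)ccc1OCc1ccccc1 | intermediate
13 | resorcinol | Oc1cccc(O)c1 | starting material
14 | 1,3-dimethoxybenzene | COc1cccc(OC)c1 | intermediate
15 | 2,6-dimethoxyphenol | COc1cccc(OC)c1O | intermediate
16 | 4-bromo-2,6-dimethoxyphenol | COc1cc(Br)cc(OC)c1O | intermediate
17 | methyl (R)-lactate | C[C@@H](O)C(=O)OC | starting material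
18 | methyl (S)-2-(4-bromo-2,6-dimethoxyphenoxy)propanoate | COc1cc(Br)cc(OC)c1O[C@@H](C)C(=O)OC | intermediate
19 | (S)-2-(4-bromo-2,6-dimethoxyphenoxy)-N-methoxy-N-methylpropanamide | COc1cc(Br)cc(OC)c1O[C@@H](C)C(=O)N(C)OC | intermediate
20 | (S)-1-(4-benzyloxy-3-methoxyphenyl)-2-(4-bromo-2,6-dimethoxyphenoxy)propan-1-one | COc1cc(Br)cc(OC)c1O[C@@H](C)C(=O)c1ccc(OCc2ccccc2)c(OC)c1 | intermediate
21 | (1S,2S)-1-(4-benzyloxy-3-methoxyphenyl)-2-(4-bromo-2,6-dimethoxyphenoxy)propan-1-ol | COc1cc(Br)cc(OC)c1O[C@@H](C)[C@@H](O)c1ccc(OCc2ccccc2)c(OC)c1 | intermediate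
22 | tert-butyl{[(1S,2S)-1-(4-benzyloxy-3-methoxyphenyl)-2-(4-bromo-2,6-dimethoxyphenoxy)propyl]oxy}dimethylsilane | COc1cc(Br)cc(OC)c1O[C@@H](C)[C@@H](O[Si](C)(C)C(C)(C)C)c1ccc(OCc2ccccc2)c(OC)c1 | intermediate
23 | 4,4''-di-O-benzyl-7''-O-TBS derivative of the target (7''S,8S,8'R,8''S) | COc1cc(C[C@H](C)[C@H](C)Cc2cc(OC)c(O[C@@H](C)[C@@H](O[Si](C)(C)C(C)(C)C)c3ccc(OCc4ccccc4)c(OC)c3)c(OC)c2)ccc1OCc1ccccc1 | intermediate
24 | 4,4''-di-O-benzyl ether of the target (7''S,8S,8'R,8''S) | COc1cc(C[C@H](C)[C@H](C)Cc2cc(OC)c(O[C@@H](C)[C@@H](O)c3ccc(OCc4ccccc4)c(OC)c3)c(OC)c2)ccc1OCc1ccccc1 | intermediate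
25 | (+)-(7''S,8S,8'R,8''S)-4,4''-dihydroxy-3,3',3'',5'-tetramethoxy-4',8''-oxy-8,8'-sesquineolignan-7''-ol | COc1cc(C[C@H](C)[C@H](C)Cc2cc(OC)c(O[C@@H](C)[C@@H](O)c3ccc(O)c(OC)c3)c(OC)c2)ccc1O | target

## Summary

Total step count: 21.

Longest linear sequence: 11 steps (resorcinol 13 through steps 11–18, then steps 19–21). The Roche ester branch is 10 steps and the anisole branches are 9 steps to the target.

Steps most likely to fail:

1. **Step 8 (proposed new CuH/Pd hydroarylation).** Hydrocupration of the hindered α-branched 1,1-dialkyl alkene may be slow, giving reduction of 4 to the arene, or the diastereoselectivity may be low. Fallback with known chemistry: hydroborate 9 with 9-BBN (substrate-controlled anti 1,2-induction), then B-alkyl Suzuki–Miyaura coupling with 4 (Pd(dppf)Cl2, aq. K3PO4, THF/DMF). The minor syn diastereomer is removed at alcohol 11.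

2. **Step 17 (CBS reduction to the threo alcohol).** The α-branched aryloxyalkyl group may compete with the aryl as the "large" substituent and erode the diastereomer ratio. Fallback: reduce ester 18 with DIBAL to (S)-2-(4-bromo-2,6-dimethoxyphenoxy)propanal and add the Grignard of 4 under chelation control (MgBr2·OEt2, CH2Cl2, −78 °C). The Cram-chelate addition gives the threo alcohol 21 directly.

3. **Step 19 (Negishi coupling of the two large fragments).** Zinc insertion into the β-branched iodide may be incomplete, or the alkylzinc may protodemetalate or homocouple before it couples with the electron-rich bromide. Fallback: oxidise 11 to the aldehyde (Dess–Martin), add the aryllithium from 22 (n-BuLi, −78 °C), and remove the new benzylic hydroxyl by Barton–McCombie deoxygenation (xanthate, Bu3SnH/AIBN) to reach 23.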